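The numbers in the tables come from a simulation for substances that don't exist.

The epsilon run levels off with D near 59.7%, just under the 65.0% its E can pay for, so we take one E per exchange. The alpha run then shows D decaying into G.

| setting | epsilon | alpha | spring | autumn | winter |
|---|---|---|---|---|---|
| Z | 0.20 M | 0.20 M | 0.20 M | 0.20 M | 0.20 M |
| E | 0.13 M | 0.54 M | 0.600 M | 0.240 M | 0.800 M |
| J | 0.10 M | 0.10 M | 0.100 M | 0.100 M | 0.100 M |
| remark | run made earlier | run made earlier |  |  |  |
| time |  |  | 4.0 d | 4.0 d | 4.0 d |

- epsilon (time / h: D / %): 4.00: 45.5; 6.00: 49.5; 8.00: 53.6; 15.0: 59.1; 20.0: 58.1; 30.0: 59.8; 50.0: 59.7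
- alpha (time / h: D / %): 6.00: 76.8; 15.0: 55.9; 20.0: 46.2; 30.0: 34.2; 40.0: 25.1; 50.0: 20.1

(scatter of a reading: 1 percentage point)

- which of these holds the largest part of the Z at the end of spring (D / G / Z)
- which of these holds the largest part of the Z at the end of autumn (D / G / Z)
- which of these holds the largest part of the Z at the end of winter (D / G / Z)
- D at the end of spring, in percent of the Z charged

- steps thought possible: Z + E <-> J + D; D + E <-> J + G; E <-> L; J -> Q

Once Z has gone, the E we count, free or not, is the excess (charged E minus two per Z) plus the D still present. If the rate is k times D times that E, then ln((excess + D)/D) climbs straight in time with slope k times excess. Alpha's excess is 0.140 M, and its readings from 15.0 h to 50.0 h give k = 0.140 /M/h.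

Spring's excess is 0.200 M. Starting the clock with all the Z as D, we reach D = 3.49% at 4.0 d, with G holding the rest. D is then small, so the counted E is nearly frozen at the excess, and D decays pseudo-first-order. Its tail half-life, the natural log of two over k times excess, is 1.03 d in spring.

Winter has the larger excess, 0.400 M, so we expect G there too. Autumn's E covers one per Z with 0.0400 M over, which would turn about 20.0% of the Z on to G and leave more as D, so we expect D to lead.

The weak link is k, taken from two readings. Other pairs give 0.140 /M/h from 6.00 h to 20.0 h and 0.138 /M/h from 30.0 h to 50.0 h, so we keep it.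

The forecast names G, D and G for spring, autumn and winter. It puts D in spring at 4.5%, “plus a little for the reverse step”, which is above our figure.

The flask gives G, D and G, with D in spring at 3.30%.

    Z + E ⇌ J + D (K = 1.10, k = 0.00100 /M/s)
    D + E ⇌ J + G (K = 0.450, k = 6.90 × 10⁻⁵ /M/s)
    E ⇌ L (K = 0.710, k = 3.10 × 10⁻⁴ /s)
    J → Q (k = 0.00410 /s)

Spring is not at rest at 4.0 d. Its D falls from 9.92% at 2.50 d to 3.30% at 4.00 d, a half-life of 0.945 d against the tail half-life of 1.03 d. In winter the same rule gives 0.516 d, and D there falls from 4.38% at 2.00 d to 0.270% at 4.00 d, a half-life of 0.498 d. Left to 40.0 d, spring shows D at 0% and G at 100%, while E moves from 20.1% to 19.5% of its charge.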